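**Retrosynthetic overview**

1. Target quinone ⇐ the corresponding 2-methoxyphenol (ring A at the arene level) by para-oxidation, the last stage of the biosynthesis.
2. Ring A ⇐ an acyclic farnesane-type C15 acid (2-methoxy-8-tigloyloxy-4,5-didehydrofarnesoic acid). Closure is head-to-tail, C1 onto C6, with loss of a C14 proton, as in bisabolyl cation → β-bisabolene. It is run at the acyl oxidation level, so the ring emerges aromatic with the C7=C14 methylene already in place.
3. C15 acid ⇐ C13 hydroxy dienone + C2 methoxyphosphonate (C2=C3); dienone ⇐ C10 hydroxy enal + acetonyl ylide (C4=C5).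
4. C10 unit ⇐ C5 enal-acetal: asymmetric allylboration sets C8 as S; cross-metathesis turns allyl into prenyl.
5. Ring order: one ring only, formed in step 6 and oxidised to the quinone in step 7.

Locants in the comments are bisabolane (farnesane) locants: C1 = carboxyl carbon of the chain = ring carbon carrying the quinone oxygen next to C2–OMe; C3 carries methyl C15; C6 carries the side chain; C7 carries C14; C8 = stereocentre.

Assumption: 1, 2, 5, 7, 10, 14 and 20 are bought as catalogue items; yields and ee are not optimised here.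

**Route**

Step 1
Reactants: 1 (2E)-4,4-dimethoxy-2-methylbut-2-enal; 2 allylboronic acid pinacol ester
Product: 4 (4S,5E)-7,7-dimethoxy-5-methylhepta-1,5-dien-4-ol, via borate ester 3 (not isolated)
Conditions: (S)-3,3′-bis(2,4,6-triisopropylphenyl)-1,1′-binaphthyl-2,2′-diyl hydrogen phosphate (5 mol%), 4 Å MS, PhMe, −30 °C; aq. NaHCO3 work-up
Reagents that add atoms: 4,4,5,5-tetramethyl-2-(prop-2-en-1-yl)-1,3,2-dioxaborolane, C=CCB1OC(C)(C)C(C)(C)O1
Why: Chiral Brønsted acid catalysed allylboration of an aldehyde through a closed six-membered chair transition state in which the (S)-phosphoric acid binds the boronate oxygen and the formyl hydrogen and so exposes the Si face of the enal, which sets the only stereocentre (C8) as S; the acetal survives because no water is present.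

Step 2
Reactants: 4 (4S,5E)-7,7-dimethoxy-5-methylhepta-1,5-dien-4-ol; 5 2-methylbut-2-ene
Product: 6 (2E,4S)-1,1-dimethoxy-3,7-dimethylocta-2,6-dien-4-ol
Conditions: second-generation Grubbs catalyst RuCl2(=CHPh)(PCy3)(H2IMes) (3 mol%), 2-methylbut-2-ene/CH2Cl2 (1:1), 40 °C
Reagents that add atoms: 2-methylbut-2-ene, CC=C(C)C
Why: Olefin cross-metathesis in which the terminal alkene trades its methylidene for the isopropylidene of the excess trisubstituted partner (propene is lost), while the trisubstituted allylic-acetal alkene is too hindered to engage and C8 is not touched.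

Step 3
Reactants: 6 (2E,4S)-1,1-dimethoxy-3,7-dimethylocta-2,6-dien-4-ol; 7 1-(triphenylphosphoranylidene)propan-2-one
Product: 9 (3E,5E,7S)-7-hydroxy-6,10-dimethylundeca-3,5,9-trien-2-one, via hydroxy enal 8 (not isolated)
Conditions: pyridinium 4-toluenesulfonate (10 mol%), acetone/H2O (10:1), 20 °C; NaHCO3, solvent switch; then 7 (1.3 equiv), PhMe, 60 °C
Reagents that add atoms: 1-(triphenylphosphoranylidene)propan-2-one, CC(=O)C=P(c1ccccc1)(c1ccccc1)c1ccccc1
Why: Mild acid hydrolysis of the allylic acetal followed, without isolation of the sensitive hydroxy enal, by a Wittig olefination with a ketone-stabilised ylide that gives the E-enone; the E geometry of the enal holds the C8 hydroxyl away from the aldehyde and the neutral ylide cannot enolise C8.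

Step 4
Reactants: 9 (3E,5E,7S)-7-hydroxy-6,10-dimethylundeca-3,5,9-trien-2-one; 10 methyl 2-(dimethoxyphosphoryl)-2-methoxyacetate; 11 sodium hydroxide
Product: 13 (2E/Z,4E,6E,8S)-8-hydroxy-2-methoxy-3,7,11-trimethyldodeca-2,4,6,10-tetraenoic acid, via methyl ester 12 (not isolated)
Conditions: 10 (2.2 equiv), NaH (3.3 equiv), THF, 0 to 45 °C; then 2 M aq. NaOH, MeOH, 45 °C; 1 M HCl to pH 4, 0 °C
Reagents that add atoms: methyl 2-(dimethoxyphosphoryl)-2-methoxyacetate, COC(=O)C(OC)P(=O)(OC)OC; sodium hydroxide, [Na+].[OH-]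
Why: Horner–Wadsworth–Emmons olefination of the methyl ketone by 1,2-addition of the phosphonate anion (as with ionone-type dienones), then saponification in the same pot; the C2=C3 geometry is of no consequence because step 6 erases it, and C8, held as its alkoxide, is not deprotonated.

Step 5
Reactants: 13 (2E/Z,4E,6E,8S)-8-hydroxy-2-methoxy-3,7,11-trimethyldodeca-2,4,6,10-tetraenoic acid; 14 (2E)-2-methylbut-2-enoyl chloride (tigloyl chloride)
Product: 15 (2E/Z,4E,6E,8S)-2-methoxy-3,7,11-trimethyl-8-{[(2E)-2-methylbut-2-enoyl]oxy}dodeca-2,4,6,10-tetraenoic acid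
Conditions: LiN(SiMe3)2 (2.05 equiv), THF, −78 °C; 14 (1.05 equiv), −78 to −20 °C; 1 M HCl to pH 4, 0 °C
Reagents that add atoms: (2E)-2-methylbut-2-enoyl chloride, C/C=C(\C)C(Cl)=O
Why: Chemoselective O-acylation of a dianion: at −78 °C the lithium alkoxide is far more nucleophilic than the lithium carboxylate, so one equivalent of the acid chloride gives the tiglate ester with retention at C8 because no bond to the stereocentre is broken.

Step 6
Reactants: 15 (2E/Z,4E,6E,8S)-2-methoxy-3,7,11-trimethyl-8-{[(2E)-2-methylbut-2-enoyl]oxy}dodeca-2,4,6,10-tetraenoic acid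
Product: 19 (3S)-2-(2-hydroxy-3-methoxy-4-methylphenyl)-6-methylhepta-1,5-dien-3-yl (2E)-2-methylbut-2-enoate, via mixed acetic anhydride 16 (not isolated), via trienylketene 17 (not isolated), via aryl acetate 18 (not isolated)
Conditions: Ac2O (6 equiv), Et3N (8 equiv), PhMe, 90 °C; evaporate; K2CO3 (0.5 equiv), MeOH, 0 °C
Reagents that add atoms: none
Why: Proposed new method: the mixed anhydride loses acetate by vinylogous E1cB deprotonation of the C7 methyl group (C14) to give trienylketene 17, whose 6π-electrocyclisation forges C1–C6 (the bond and the C14 proton loss of the bisabolyl cation to β-bisabolene sequence) and whose cyclohexadienone tautomerises at once to the phenol, which is trapped as acetate 18 and freed by selective methanolysis; the closest known reaction types are the Ac2O/acetate benzannulation of unsaturated acids (Stobbe-type naphthol synthesis) and the dienylketene electrocyclisation of the Danheiser benzannulation, all three alkene geometries of 15 are erased on the way, and C8 is not touched.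

Step 7
Reactants: 19 (3S)-2-(2-hydroxy-3-methoxy-4-methylphenyl)-6-methylhepta-1,5-dien-3-yl (2E)-2-methylbut-2-enoate; 20 potassium nitrosodisulfonate (KSO3)2NO
Product: 21 (3S)-2-(5-methoxy-4-methyl-3,6-dioxocyclohexa-1,4-dien-1-yl)-6-methylhepta-1,5-dien-3-yl (2E)-2-methylbut-2-enoate (CNP0232608.4)
Conditions: (KSO3)2NO (2.5 equiv), KH2PO4 buffer, acetone/H2O, 20 °C
Reagents that add atoms: potassium nitrosodisulfonate, [K+].[K+].[O]N(S(=O)(=O)[O-])S(=O)(=O)[O-]
Why: Teuber oxidation of a phenol with a free para position: the phenoxyl radical is captured at C4 by a second equivalent of the nitroxyl radical and collapses to the 1,4-benzoquinone, the laboratory counterpart of the phenol-to-quinone oxidation that ends the biosynthesis, and the alkenes, the tiglate and C8 are inert to this one-electron oxidant.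

**Compound list**

1 | (2E)-4,4-dimethoxy-2-methylbut-2-enal | O=C/C(C)=C/C(OC)OC | starting material
2 | 4,4,5,5-tetramethyl-2-(prop-2-en-1-yl)-1,3,2-dioxaborolane (allylboronic acid pinacol ester) | C=CCB1OC(C)(C)C(C)(C)O1 | starting material
3 | 2-{[(4S,5E)-7,7-dimethoxy-5-methylhepta-1,5-dien-4-yl]oxy}-4,4,5,5-tetramethyl-1,3,2-dioxaborolane | COC(OC)/C=C(C)/[C@H](CC=C)OB1OC(C)(C)C(C)(C)O1 | intermediate
4 | (4S,5E)-7,7-dimethoxy-5-methylhepta-1,5-dien-4-ol | COC(OC)/C=C(C)/[C@H](CC=C)O | intermediate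
5 | 2-methylbut-2-ene | CC=C(C)C | starting material
6 | (2E,4S)-1,1-dimethoxy-3,7-dimethylocta-2,6-dien-4-ol | COC(OC)/C=C(C)/[C@H](CC=C(C)C)O | intermediate
7 | 1-(triphenylphosphoranylidene)propan-2-one | CC(=O)C=P(c1ccccc1)(c1ccccc1)c1ccccc1 | starting material
8 | (2E,4S)-4-hydroxy-3,7-dimethylocta-2,6-dienal | O=C/C=C(C)/[C@H](CC=C(C)C)O | intermediate
9 | (3E,5E,7S)-7-hydroxy-6,10-dimethylundeca-3,5,9-trien-2-one | CC(=O)/C=C/C=C(C)/[C@H](CC=C(C)C)O | intermediate
10 | methyl 2-(dimethoxyphosphoryl)-2-methoxyacetate | COC(=O)C(OC)P(=O)(OC)OC | starting material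
11 | sodium hydroxide | [Na+].[OH-] | starting material
12 | methyl (2E/Z,4E,6E,8S)-8-hydroxy-2-methoxy-3,7,11-trimethyldodeca-2,4,6,10-tetraenoate | COC(=O)C(OC)=C(C)/C=C/C=C(C)/[C@H](CC=C(C)C)O | intermediate
13 | (2E/Z,4E,6E,8S)-8-hydroxy-2-methoxy-3,7,11-trimethyldodeca-2,4,6,10-tetraenoic acid | OC(=O)C(OC)=C(C)/C=C/C=C(C)/[C@H](CC=C(C)C)O | intermediate
14 | (2E)-2-methylbut-2-enoyl chloride (tigloyl chloride) | C/C=C(\C)C(Cl)=O | starting material
15 | (2E/Z,4E,6E,8S)-2-methoxy-3,7,11-trimethyl-8-{[(2E)-2-methylbut-2-enoyl]oxy}dodeca-2,4,6,10-tetraenoic acid | OC(=O)C(OC)=C(C)/C=C/C=C(C)/[C@H](CC=C(C)C)OC(=O)/C(C)=C/C | intermediate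
16 | acetic (2E/Z,4E,6E,8S)-2-methoxy-3,7,11-trimethyl-8-{[(2E)-2-methylbut-2-enoyl]oxy}dodeca-2,4,6,10-tetraenoic anhydride | CC(=O)OC(=O)C(OC)=C(C)/C=C/C=C(C)/[C@H](CC=C(C)C)OC(=O)/C(C)=C/C | intermediate
17 | (3Z,5E,8S)-2-methoxy-3,11-dimethyl-7-methylidene-1-oxododeca-1,3,5,10-tetraen-8-yl (2E)-2-methylbut-2-enoate (trienylketene) | O=C=C(OC)/C(C)=C\C=C\C(=C)[C@H](CC=C(C)C)OC(=O)/C(C)=C/C | intermediate
18 | (3S)-2-[2-(acetyloxy)-3-methoxy-4-methylphenyl]-6-methylhepta-1,5-dien-3-yl (2E)-2-methylbut-2-enoate | CC(=O)Oc1c(OC)c(C)ccc1C(=C)[C@H](CC=C(C)C)OC(=O)/C(C)=C/C | intermediate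
19 | (3S)-2-(2-hydroxy-3-methoxy-4-methylphenyl)-6-methylhepta-1,5-dien-3-yl (2E)-2-methylbut-2-enoate | Oc1c(OC)c(C)ccc1C(=C)[C@H](CC=C(C)C)OC(=O)/C(C)=C/C | intermediate
20 | potassium nitrosodisulfonate, (KSO3)2NO | [K+].[K+].[O]N(S(=O)(=O)[O-])S(=O)(=O)[O-] | starting material
21 | (3S)-2-(5-methoxy-4-methyl-3,6-dioxocyclohexa-1,4-dien-1-yl)-6-methylhepta-1,5-dien-3-yl (2E)-2-methylbut-2-enoate | C=C(C1=CC(=O)C(C)=C(OC)C1=O)[C@H](CC=C(C)C)OC(=O)/C(C)=C/C | target

**Totals and risks**

Total step count: 7. Longest linear sequence: 7 (the route is fully linear from 1).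

The three steps most likely to fail:

Step 6 (ring closure). The ketene must form with the Z geometry at the new C3=C4 bond. Deprotonation at C8 instead of C14 would give an enol ester by-product or erode the ee. Fallback, from 15 back to 19: replace the thermal, neutral ketene route by a cold, stepwise cationic closure. Treat 15 with 1-chloro-N,N,2-trimethylprop-1-en-1-amine (CH2Cl2, 0 °C) to give (2E/Z,4E,6E,8S)-2-methoxy-3,7,11-trimethyl-8-{[(2E)-2-methylbut-2-enoyl]oxy}dodeca-2,4,6,10-tetraenoyl chloride F1. Ionise it with AgOSO2CF3 and 2,6-di-tert-butyl-4-methylpyridine (CH2Cl2, −78 to 0 °C). The delocalised trienoyl cation can rotate about its former double bonds, acylates the C6=C7 alkene in a Friedel–Crafts-type closure of C1 onto C6, and the hindered base removes the C14 proton. The dienone tautomerises to 19 without heat and without the acetate detour.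

Step 3 (hydroxy enal). Under acid, 8 can isomerise to the Z-enal and cyclodehydrate to a 2-prenyl-3-methylfuran. Fallback, from 6 back to 9: mask the hydroxyl before the aldehyde is unveiled. Silylate 6 (tert-butyldimethylsilyl chloride, imidazole, DMF) to tert-butyl{[(2E,4S)-1,1-dimethoxy-3,7-dimethylocta-2,6-dien-4-yl]oxy}dimethylsilane F2. Hydrolysis as in step 3 then gives (2E,4S)-4-{[tert-butyl(dimethyl)silyl]oxy}-3,7-dimethylocta-2,6-dienal F3, which cannot close to the furan. Wittig reaction with 7 gives (3E,5E,7S)-7-{[tert-butyl(dimethyl)silyl]oxy}-6,10-dimethylundeca-3,5,9-trien-2-one F4, and HF·pyridine (THF, 0 °C) returns 9.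

Step 4 (olefination of the dienone). The hindered methoxyphosphonate anion may add slowly or in a conjugate sense to the hydroxy dienone. Fallback, from 6 (hydrolysed to 8 as in step 3) back to 13: make C4=C5 instead of C2=C3. Prepare methyl 2-methoxy-3-methylbut-2-enoate F5 from acetone and 10 (NaH, THF). Deprotonate F5 at its γ-methyl group with KOC(CH3)3 (THF, −20 to 20 °C) and add 8. The vinylogous aldol adduct lactonises to (6RS)-6-[(1E,3S)-3-hydroxy-2,6-dimethylhepta-1,5-dien-1-yl]-3-methoxy-4-methyl-5,6-dihydro-2H-pyran-2-one F6. Base-induced ring-opening elimination in the same pot then gives the (2E)-isomer of acid 13 directly, bypassing 9 and 12.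

**Further compounds**

F1 | step 6 | (2E/Z,4E,6E,8S)-2-methoxy-3,7,11-trimethyl-8-{[(2E)-2-methylbut-2-enoyl]oxy}dodeca-2,4,6,10-tetraenoyl chloride | ClC(=O)C(OC)=C(C)/C=C/C=C(C)/[C@H](CC=C(C)C)OC(=O)/C(C)=C/C
F2 | step 3 | tert-butyl{[(2E,4S)-1,1-dimethoxy-3,7-dimethylocta-2,6-dien-4-yl]oxy}dimethylsilane | COC(OC)/C=C(C)/[C@H](CC=C(C)C)O[Si](C)(C)C(C)(C)C
F3 | step 3 | (2E,4S)-4-{[tert-butyl(dimethyl)silyl]oxy}-3,7-dimethylocta-2,6-dienal | O=C/C=C(C)/[C@H](CC=C(C)C)O[Si](C)(C)C(C)(C)C
F4 | step 3 | (3E,5E,7S)-7-{[tert-butyl(dimethyl)silyl]oxy}-6,10-dimethylundeca-3,5,9-trien-2-one | CC(=O)/C=C/C=C(C)/[C@H](CC=C(C)C)O[Si](C)(C)C(C)(C)C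
F5 | step 4 | methyl 2-methoxy-3-methylbut-2-enoate | COC(=O)C(OC)=C(C)C
F6 | step 4 | (6RS)-6-[(1E,3S)-3-hydroxy-2,6-dimethylhepta-1,5-dien-1-yl]-3-methoxy-4-methyl-5,6-dihydro-2H-pyran-2-one | COC1=C(C)CC(/C=C(C)/[C@H](CC=C(C)C)O)OC1=O
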